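**Retrosynthetic overview**
- The C5 benzoate comes from the only cis-diol (O4/O5) through a cyclic orthobenzoate, and the C7 benzoate from a primary allylic alcohol obtained by reducing a C1 ester.
- Feature: in the cyclohexene ring (C1 bears C7H2OBz, C2 is the alkene CH, C3–C6 each carry oxygen), C1 is the α-carbon of an enoate once C7 is an ester and C6 is the adjacent carbinol. C3, C4 and C5 carry the configuration of C2, C3 and C4 of D-arabinose.
- Key disconnection: the C1–C6 bond, made by an intramolecular phosphine-catalysed Morita–Baylis–Hillman reaction of an acyclic enoate aldehyde. This closes the only ring and sets C6.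
- The enoate aldehyde comes from D-arabinose 3,4-acetonide by Wittig extension, bis-silylation, primary desilylation and oxidation.

Key step: step 6

Assumption: lactol 2 is used as its anomeric mixture, since both anomers react through the same open-chain hydroxy aldehyde. Ring atoms of all cyclohexenes are numbered as in the overview.

**Step 1**
Reactants: 1 D-arabinose
Product: 2 3,4-O-isopropylidene-D-arabinopyranose
Conditions: 2,2-dimethoxypropane (1.5 equiv), TsOH·H2O (cat.), DMF, rt; Et3N quench
Reagents that add atoms: 2,2-dimethoxypropane, COC(C)(C)OC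
Why: Acid-catalysed transketalisation of the pyranose form should engage its only cis-vicinal diol (O3/O4) as a cis-fused dioxolane, with no stereocentre of the later ring touched.

**Step 2**
Reactants: 2 3,4-O-isopropylidene-D-arabinopyranose; 3 ethyl (triphenylphosphoranylidene)acetate
Product: 4 ethyl (2E,4R,5S,6R)-4,7-dihydroxy-5,6-(isopropylidenedioxy)hept-2-enoate
Conditions: 3 (1.3 equiv), PhCO2H (cat.), CH2Cl2, reflux
Reagents that add atoms: none
Why: Wittig olefination of the lactol through its open hydroxy-aldehyde form with a stabilised ylide in an aprotic solvent should give the E-enoate, which cannot lactonise onto the γ-hydroxyl, while the three carbinol centres are untouched.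

**Step 3**
Reactants: 4 ethyl (2E,4R,5S,6R)-4,7-dihydroxy-5,6-(isopropylidenedioxy)hept-2-enoate
Product: 5 ethyl (2E,4R,5R,6R)-4,7-bis(tert-butyldimethylsilyloxy)-5,6-(isopropylidenedioxy)hept-2-enoate
Conditions: TBSCl (2.6 equiv), imidazole (5 equiv), DMF, rt to 40 °C
Reagents that add atoms: tert-butyldimethylsilyl chloride, CC(C)(C)[Si](C)(C)Cl
Why: Imidazole-promoted silylation should cap both hydroxyls and so remove any chance of oxa-Michael addition to the enoate.

**Step 4**
Reactants: 5 ethyl (2E,4R,5R,6R)-4,7-bis(tert-butyldimethylsilyloxy)-5,6-(isopropylidenedioxy)hept-2-enoate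
Product: 6 ethyl (2E,4R,5R,6R)-4-(tert-butyldimethylsilyloxy)-7-hydroxy-5,6-(isopropylidenedioxy)hept-2-enoate
Conditions: HF·pyridine, pyridine, THF, 0 °C to rt
Reagents that add atoms: none
Why: Buffered fluoride-mediated desilylation should cleave the unhindered primary silyl ether much faster than the hindered secondary allylic one, and the acetonide is stable to pyridine-buffered HF.

**Step 5**
Reactants: 6 ethyl (2E,4R,5R,6R)-4-(tert-butyldimethylsilyloxy)-7-hydroxy-5,6-(isopropylidenedioxy)hept-2-enoate
Product: 7 ethyl (2E,4R,5R,6S)-4-(tert-butyldimethylsilyloxy)-5,6-(isopropylidenedioxy)-7-oxohept-2-enoate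
Conditions: Dess–Martin periodinane (1.3 equiv), CH2Cl2, 0 °C to rt; short silica plug, used at once
Reagents that add atoms: none
Why: Dess–Martin oxidation is close to neutral and should deliver the α-alkoxy aldehyde without epimerising the dioxolane carbon next to it.

**Step 6**
Reactants: 7 ethyl (2E,4R,5R,6S)-4-(tert-butyldimethylsilyloxy)-5,6-(isopropylidenedioxy)-7-oxohept-2-enoate
Product: 8 ethyl (3R,4R,5R,6S)-3-(tert-butyldimethylsilyloxy)-6-hydroxy-4,5-(isopropylidenedioxy)cyclohex-1-ene-1-carboxylate
Conditions: PMe3 (0.5 equiv, 1 M in THF), t-AmOH, 0.02 M, rt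
Reagents that add atoms: none
Why: PMe3 adds reversibly to C2 of the enoate (either alkene geometry gives the same phosphonium enolate), the C1 enolate attacks the tethered C6 aldehyde, and alcohol-assisted proton transfer from C1 followed by E1cB loss of PMe3 restores the C1=C2 bond. The closest known reaction type is the phosphine-catalysed intramolecular Morita–Baylis–Hillman cyclisation of ω-formyl enoates and enones to 6-hydroxycyclohexene carboxylates. The cyclohexene closes by a 6-exo-trig (6-enolexo) aldol, helped by the cis-dioxolane, which holds the C3 arm and the formyl group on the same face. The new C6 stereocentre is controlled by the neighbouring C5 dioxolane oxygen: the formyl group should react through the rotamer with C=O anti to the C5–O bond in a chair-like transition state, so that the carbinol oxygen ends trans to O5 on the convex face of the cis-fused bicycle, and reversibility of the aldol step should drain the cis epimer to this one. The step needs conjugate addition without epimerisation at C5 or β-elimination at C3; the small, weakly basic phosphine in a hindered protic solvent and the poor leaving ability of the silyloxy group are expected to secure this.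

**Step 7**
Reactants: 8 ethyl (3R,4R,5R,6S)-3-(tert-butyldimethylsilyloxy)-6-hydroxy-4,5-(isopropylidenedioxy)cyclohex-1-ene-1-carboxylate
Product: 9 (3R,4R,5R,6S)-3-(tert-butyldimethylsilyloxy)-1-(hydroxymethyl)-4,5-(isopropylidenedioxy)cyclohex-1-en-6-ol
Conditions: DIBAL-H (3.5 equiv), CH2Cl2, −78 to −20 °C; aq. Na/K tartrate
Reagents that add atoms: none
Why: DIBAL-H should reduce the α,β-unsaturated ester by 1,2-addition to the allylic alcohol at low temperature, leaving the silyl ether, the acetonide and all stereocentres untouched.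

**Step 8**
Reactants: 9 (3R,4R,5R,6S)-3-(tert-butyldimethylsilyloxy)-1-(hydroxymethyl)-4,5-(isopropylidenedioxy)cyclohex-1-en-6-ol; 10 benzoyl chloride
Product: 11 [(3R,4R,5R,6S)-3-(tert-butyldimethylsilyloxy)-6-hydroxy-4,5-(isopropylidenedioxy)cyclohex-1-en-1-yl]methyl benzoate
Conditions: 10 (1.05 equiv), pyridine, CH2Cl2, −40 to −20 °C
Reagents that add atoms: none
Why: In this acylation the primary allylic hydroxyl is far less hindered than the secondary C6 carbinol, which is flanked by the C1 substituent and the dioxolane, so one equivalent of acid chloride at low temperature should esterify O7 only.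

**Step 9**
Reactants: 11 [(3R,4R,5R,6S)-3-(tert-butyldimethylsilyloxy)-6-hydroxy-4,5-(isopropylidenedioxy)cyclohex-1-en-1-yl]methyl benzoate
Product: 12 [(3R,4S,5R,6S)-3,4,5,6-tetrahydroxycyclohex-1-en-1-yl]methyl benzoate
Conditions: TFA/H2O (4:1), 0 °C to rt; evaporate, co-evaporate with toluene
Reagents that add atoms: none
Why: Aqueous acid should hydrolyse the ketal and cleave the secondary silyl ether in one operation, while the benzoate survives and every ring C–O bond stays intact, so no stereocentre can change.

**Step 10**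
Reactants: 12 [(3R,4S,5R,6S)-3,4,5,6-tetrahydroxycyclohex-1-en-1-yl]methyl benzoate
Product: 14 [(3R,4S,5R,6S)-5-(benzoyloxy)-3,4,6-trihydroxycyclohex-1-en-1-yl]methyl benzoate, via 4,5-cyclic methyl orthobenzoate 13 (not isolated)
Conditions: PhC(OMe)3 (1.3 equiv), CSA (5 mol %), MeCN, rt; then AcOH/H2O (4:1), rt
Reagents that add atoms: trimethyl orthobenzoate, COC(OC)(OC)c1ccccc1; water, O
Why: Acid-catalysed orthoester exchange should engage only the cis-diol O4/O5 as a 2-methoxy-2-phenyl-1,3-dioxolane, and mild aqueous acid should open it through the hemiorthoester to the ester on the axial oxygen, which is O5 when the C6 hydroxyl sits pseudo-axial to avoid A(1,2) strain with the C1 substituent, with no C–O ring bond broken.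

**Compound list**
1 | D-arabinose | O=C[C@@H](O)[C@H](O)[C@H](O)CO | starting material
2 | 3,4-O-isopropylidene-D-arabinopyranose (anomeric mixture) | OC1[C@@H](O)[C@@H]2OC(C)(C)O[C@@H]2CO1 | intermediate
3 | ethyl (triphenylphosphoranylidene)acetate | CCOC(=O)C=P(c1ccccc1)(c1ccccc1)c1ccccc1 | starting material
4 | ethyl (2E,4R,5S,6R)-4,7-dihydroxy-5,6-(isopropylidenedioxy)hept-2-enoate | CCOC(=O)/C=C/[C@@H](O)[C@@H]1OC(C)(C)O[C@@H]1CO | intermediate
5 | ethyl (2E,4R,5R,6R)-4,7-bis(tert-butyldimethylsilyloxy)-5,6-(isopropylidenedioxy)hept-2-enoate | CCOC(=O)/C=C/[C@@H](O[Si](C)(C)C(C)(C)C)[C@@H]1OC(C)(C)O[C@@H]1CO[Si](C)(C)C(C)(C)C | intermediate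
6 | ethyl (2E,4R,5R,6R)-4-(tert-butyldimethylsilyloxy)-7-hydroxy-5,6-(isopropylidenedioxy)hept-2-enoate | CCOC(=O)/C=C/[C@@H](O[Si](C)(C)C(C)(C)C)[C@@H]1OC(C)(C)O[C@@H]1CO | intermediate
7 | ethyl (2E,4R,5R,6S)-4-(tert-butyldimethylsilyloxy)-5,6-(isopropylidenedioxy)-7-oxohept-2-enoate | CCOC(=O)/C=C/[C@@H](O[Si](C)(C)C(C)(C)C)[C@@H]1OC(C)(C)O[C@@H]1C=O | intermediate
8 | ethyl (3R,4R,5R,6S)-3-(tert-butyldimethylsilyloxy)-6-hydroxy-4,5-(isopropylidenedioxy)cyclohex-1-ene-1-carboxylate | CCOC(=O)C1=C[C@@H](O[Si](C)(C)C(C)(C)C)[C@@H]2OC(C)(C)O[C@@H]2[C@H]1O | intermediate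
9 | (3R,4R,5R,6S)-3-(tert-butyldimethylsilyloxy)-1-(hydroxymethyl)-4,5-(isopropylidenedioxy)cyclohex-1-en-6-ol | OCC1=C[C@@H](O[Si](C)(C)C(C)(C)C)[C@@H]2OC(C)(C)O[C@@H]2[C@H]1O | intermediate
10 | benzoyl chloride | O=C(Cl)c1ccccc1 | starting material
11 | [(3R,4R,5R,6S)-3-(tert-butyldimethylsilyloxy)-6-hydroxy-4,5-(isopropylidenedioxy)cyclohex-1-en-1-yl]methyl benzoate | O=C(OCC1=C[C@@H](O[Si](C)(C)C(C)(C)C)[C@@H]2OC(C)(C)O[C@@H]2[C@H]1O)c1ccccc1 | intermediate
12 | [(3R,4S,5R,6S)-3,4,5,6-tetrahydroxycyclohex-1-en-1-yl]methyl benzoate | O=C(OCC1=C[C@@H](O)[C@H](O)[C@H](O)[C@H]1O)c1ccccc1 | intermediate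
13 | [3,6-dihydroxy-4,5-(α-methoxybenzylidenedioxy)cyclohex-1-en-1-yl]methyl benzoate (4,5-cyclic methyl orthobenzoate of 12, ring configuration as in 12, orthoester carbon as epimer mixture) | O=C(OCC1=C[C@@H](O)[C@@H]2OC(OC)(c3ccccc3)O[C@@H]2[C@H]1O)c1ccccc1 | intermediate
14 | [(3R,4S,5R,6S)-5-(benzoyloxy)-3,4,6-trihydroxycyclohex-1-en-1-yl]methyl benzoate | O=C(OCC1=C[C@@H](O)[C@H](O)[C@H](OC(=O)c2ccccc2)[C@H]1O)c1ccccc1 | target

**Step count**
Total steps: 10. Longest linear sequence: 10 steps, from D-arabinose.

**Steps most likely to fail**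

Step 6. The phosphine may add too slowly to the hindered γ-silyloxy enoate, the aldehyde may epimerise at C5 before closure, or the facial selectivity at C6 may be poor. The fallback forms the same C1–C6 bond by an anionic tandem thia-Michael/aldol and sets out from aldehyde 7. Lithium benzenethiolate (PhSH, n-BuLi, THF, −78 °C) should add to C2, and the ester enolate should close onto the aldehyde to give ethyl 3-(tert-butyldimethylsilyloxy)-6-hydroxy-4,5-(isopropylidenedioxy)-2-(phenylsulfanyl)cyclohexane-1-carboxylate F1. Oxidation with mCPBA (2.2 equiv, CH2Cl2, 0 °C) should give the corresponding phenyl sulfone F2. DBU (CH2Cl2, 0 °C) should then expel benzenesulfinate by E1cB, which needs no syn hydrogen, and the route is rejoined at 8.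

Step 10. The hemiorthoester may open toward the C4 ester if the reacting half-chair carries O4 axial, or the ester may migrate between O4 and O5. The fallback uses the opposite selectivity rule and sets out from tetraol 12. Bu2SnO (MeOH, reflux, then evaporation) should give the 4,5-O-dibutylstannylene acetal F3, and benzoyl chloride 10 (1.0 equiv, dioxane, rt) should then acylate the equatorial oxygen of the cis pair. This is the complementary outcome to orthoester opening, and the route is rejoined at 14.

Step 2. The primary hydroxyl may add to the new enoate (oxa-Michael closure to a C-glycoside) under the basic ylide, or Z-enoate may form and lactonise onto the γ-hydroxyl. The fallback never has a free hydroxyl beside the enoate and sets out from lactol 2. Methylenation (Ph3PCH3Br, KOtBu, THF, 0 °C to rt) should give 1,2-dideoxy-4,5-O-isopropylidene-D-arabino-hex-1-enitol F4. Silylation (TBSCl, imidazole, DMF) should give its 3,6-bis-O-(tert-butyldimethylsilyl) ether F5. Cross-metathesis with ethyl acrylate (Hoveyda–Grubbs II, CH2Cl2, 40 °C) should then install the E-enoate, and the route is rejoined at 5.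

**Further compounds**
F1 | step 6 | ethyl 3-(tert-butyldimethylsilyloxy)-6-hydroxy-4,5-(isopropylidenedioxy)-2-(phenylsulfanyl)cyclohexane-1-carboxylate (C1/C2 epimers) | CCOC(=O)C1C(Sc2ccccc2)[C@@H](O[Si](C)(C)C(C)(C)C)[C@@H]2OC(C)(C)O[C@@H]2[C@H]1O
F2 | step 6 | ethyl 2-(benzenesulfonyl)-3-(tert-butyldimethylsilyloxy)-6-hydroxy-4,5-(isopropylidenedioxy)cyclohexane-1-carboxylate (C1/C2 epimers) | CCOC(=O)C1C(S(=O)(=O)c2ccccc2)[C@@H](O[Si](C)(C)C(C)(C)C)[C@@H]2OC(C)(C)O[C@@H]2[C@H]1O
F3 | step 10 | [4,5-O-(dibutylstannylene)-3,6-dihydroxycyclohex-1-en-1-yl]methyl benzoate (ring configuration as in 12) | O=C(OCC1=C[C@@H](O)[C@@H]2O[Sn](CCCC)(CCCC)O[C@@H]2[C@H]1O)c1ccccc1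
F4 | step 2 | 1,2-dideoxy-4,5-O-isopropylidene-D-arabino-hex-1-enitol | C=C[C@@H](O)[C@@H]1OC(C)(C)O[C@@H]1CO
F5 | step 2 | 3,6-bis-O-(tert-butyldimethylsilyl)-1,2-dideoxy-4,5-O-isopropylidene-D-arabino-hex-1-enitol | C=C[C@@H](O[Si](C)(C)C(C)(C)C)[C@@H]1OC(C)(C)O[C@@H]1CO[Si](C)(C)C(C)(C)C
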